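**Strategy.** Everything rests on cutting the sp–sp2 single bond between C5' (alkyne) and C6' (alkene) of the (6'E)-hexadec-6'-en-4'-ynyl chain on ring carbon C6. A Sonogashira coupling of the terminal alkyne of the finished, unprotected (3S,6R)-6-methoxy-1,2-dioxane-3-acetic acid with (E)-1-iodoundec-1-ene forms this bond and the whole conjugated enyne in the last operation. It exploits the acidic alkyne C–H and the fixed geometry of the iodide; because the E-alkene arrives last, it never meets the ozone that creates the C6 peroxyketal. The dioxane ring (O1, O2, C3–C6) is closed beforehand by 6-exo displacement of a C3 mesylate by a C6 hydroperoxyketal.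

Key step: step 11

Remark 1: tert-butyl(but-3-en-1-yloxy)dimethylsilane (1) is taken as a catalogue compound; otherwise it is one silylation away from but-3-en-1-ol.
Remark 2: the target is (3S,6R), with the C6 methoxy group cis to the C3 side chain. C6 is not controlled in the ozonolysis, so both C6 epimers are carried through ring closure and the (3S,6R) isomer is separated in step 7.

Step 1
Reactants: 1 tert-butyl(but-3-en-1-yloxy)dimethylsilane
Product: 2 rac-tert-butyldimethyl[2-(oxiran-2-yl)ethoxy]silane
Conditions: mCPBA, CH2Cl2, 0 °C → rt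
Reagents that add atoms: mCPBA (3-chloroperoxybenzoic acid), OOC(=O)c1cccc(Cl)c1
Why: Prilezhaev epoxidation of the terminal alkene should give the racemic epoxide, and the silyl ether is inert to the peracid.

Step 2
Reactants: 2 rac-tert-butyldimethyl[2-(oxiran-2-yl)ethoxy]silane
Product: 3 tert-butyldimethyl{2-[(2S)-oxiran-2-yl]ethoxy}silane
Conditions: (S,S)-N,N'-bis(3,5-di-tert-butylsalicylidene)cyclohexane-1,2-diamine cobalt acetate, (salen)Co(OAc), trivalent cobalt (0.5 mol%), H2O (0.55 equiv), THF, 0 °C → rt; distillation
Reagents that add atoms: none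
Why: In the Jacobsen hydrolytic kinetic resolution the (S,S)-catalyst (the antipode that hydrates the R epoxide) should leave the (S)-epoxide enantioenriched, which fixes the centre that becomes C3 after the inversion in step 7.

Step 3
Reactants: 4 (4-bromobut-1-yn-1-yl)trimethylsilane; 5 3-chloro-2-(chloromethyl)prop-1-ene
Product: 7 [6-(chloromethyl)hept-6-en-1-yn-1-yl]trimethylsilane, via butynyl Grignard reagent 6 (not isolated)
Conditions: Mg, THF, rt (on 4); then added to 5 (3 equiv), CuI (5 mol%), THF, −20 → 0 °C
Reagents that add atoms: none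
Why: Copper-catalysed allylic substitution of the symmetrical dichloride by the Grignard reagent gives the same product by SN2 or SN2' attack, and the excess of 5 should suppress double substitution.

Step 4
Reactants: 7 [6-(chloromethyl)hept-6-en-1-yn-1-yl]trimethylsilane; 3 tert-butyldimethyl{2-[(2S)-oxiran-2-yl]ethoxy}silane
Product: 9 (3R)-1-[(tert-butyldimethylsilyl)oxy]-6-methylidene-11-(trimethylsilyl)undec-10-yn-3-ol, via allylic Grignard reagent 8 (not isolated)
Conditions: Mg (3 equiv), THF, 0 °C, slow addition of 7; then CuI (10 mol%), 3, −30 → 0 °C; aq NH4Cl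
Reagents that add atoms: none
Why: Copper-catalysed opening of the terminal epoxide by the 2-substituted allylic Grignard reagent (both allyl termini equivalent) should occur at the unsubstituted carbon, leaving the stereocentre untouched (the descriptor becomes R only through a change of priorities).

Step 5
Reactants: 9 (3R)-1-[(tert-butyldimethylsilyl)oxy]-6-methylidene-11-(trimethylsilyl)undec-10-yn-3-ol
Product: 10 (3R)-1-[(tert-butyldimethylsilyl)oxy]-6-methylidene-11-(trimethylsilyl)undec-10-yn-3-yl methanesulfonate
Conditions: MsCl, Et3N, CH2Cl2, 0 °C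
Reagents that add atoms: methanesulfonyl chloride, CS(=O)(=O)Cl
Why: Sulfonylation of the secondary alcohol proceeds at oxygen with retention and turns C3 into the electrophile for ring closure.

Step 6
Reactants: 10 (3R)-1-[(tert-butyldimethylsilyl)oxy]-6-methylidene-11-(trimethylsilyl)undec-10-yn-3-yl methanesulfonate
Product: 11 (3R)-1-[(tert-butyldimethylsilyl)oxy]-6-hydroperoxy-6-methoxy-11-(trimethylsilyl)undec-10-yn-3-yl methanesulfonate (both C6 epimers)
Conditions: O3, CH2Cl2/MeOH (4:1), NaHCO3, −78 °C, Sudan Red 7B end point; warm under N2, concentrate cold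
Reagents that add atoms: ozone, [O-][O+]=O; methanol, CO
Why: In this Criegee ozonolysis the 1,1-disubstituted alkene should cleave to the ketone oxide and formaldehyde, methanol traps the ketone oxide as the α-methoxy hydroperoxide, and the far less reactive silylalkyne is spared by stopping at the indicator end point; C6 forms without control.

Step 7
Reactants: 11 (3R)-1-[(tert-butyldimethylsilyl)oxy]-6-hydroperoxy-6-methoxy-11-(trimethylsilyl)undec-10-yn-3-yl methanesulfonate (both C6 epimers)
Product: 12 tert-butyl(2-{(3S,6R)-6-methoxy-6-[5-(trimethylsilyl)pent-4-yn-1-yl]-1,2-dioxan-3-yl}ethoxy)dimethylsilane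
Conditions: KOtBu (1.1 equiv), 18-crown-6 (0.2 equiv), toluene, 0 °C → rt; chromatographic separation of the C6 epimers
Reagents that add atoms: none
Why: In this intramolecular peroxide O-alkylation (Williamson type) the potassium hydroperoxide anion should displace the secondary mesylate in a 6-exo-tet SN2 closure with inversion, turning (3R) into (3S); both C6 epimers of 11 are expected to close, so the (3S,6R) isomer 12 (axial methoxy, both carbon substituents equatorial) is separated by chromatography from its (3S,6S) epimer, which is set aside.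

Step 8
Reactants: 12 tert-butyl(2-{(3S,6R)-6-methoxy-6-[5-(trimethylsilyl)pent-4-yn-1-yl]-1,2-dioxan-3-yl}ethoxy)dimethylsilane
Product: 13 2-[(3S,6R)-6-methoxy-6-(pent-4-yn-1-yl)-1,2-dioxan-3-yl]ethan-1-ol
Conditions: Bu4NF (2.5 equiv), THF, 0 °C → rt
Reagents that add atoms: none
Why: Fluoride should cleave both the O–Si bond of the silyl ether and the alkynyl C–Si bond in one operation, while the dialkyl peroxyketal is inert to fluoride.

Step 9
Reactants: 13 2-[(3S,6R)-6-methoxy-6-(pent-4-yn-1-yl)-1,2-dioxan-3-yl]ethan-1-ol
Product: 14 2-[(3S,6R)-6-methoxy-6-(pent-4-yn-1-yl)-1,2-dioxan-3-yl]acetic acid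
Conditions: TEMPO (0.2 equiv), PhI(OAc)2 (2.2 equiv), MeCN/H2O (1:1), rt
Reagents that add atoms: water, O
Why: The oxoammonium-mediated oxidation (TEMPO with PhI(OAc)2 in aqueous acetonitrile) should take the primary alcohol through the aldehyde hydrate to the acid under near-neutral conditions that spare the peroxide, the ketal and the terminal alkyne.

Step 10
Reactants: 15 undec-1-yne
Product: 17 (E)-1-iodoundec-1-ene, via E-alkenylalane 16 (not isolated)
Conditions: iBu2AlH (1.0 equiv), hexane, 50 °C; then I2, THF, −50 °C → rt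
Reagents that add atoms: iodine, II
Why: Zweifel hydroalumination adds Al–H syn across the terminal alkyne and iodinolysis of the C–Al bond proceeds with retention, so the E geometry should be set cleanly.

Step 11
Reactants: 14 2-[(3S,6R)-6-methoxy-6-(pent-4-yn-1-yl)-1,2-dioxan-3-yl]acetic acid; 17 (E)-1-iodoundec-1-ene
Product: 18 2-[(3S,6R)-6-[(6E)-hexadec-6-en-4-yn-1-yl]-6-methoxy-1,2-dioxan-3-yl]acetic acid
Conditions: PdCl2(PPh3)2 (3 mol%), CuI (6 mol%), iPr2NH (5 equiv), THF, degassed, rt; work-up at pH 4
Reagents that add atoms: none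
Why: Sonogashira coupling: zerovalent palladium formed in situ inserts into the C–I bond of 17 with retention, the copper acetylide generated from 14, CuI and iPr2NH transmetalates, and reductive elimination forms the sp–sp2 bond of the enyne. The closest known reaction type is the Pd/Cu alkynylation of alkenyl iodides, which is expected to tolerate a 3-alkoxy-1,2-dioxane on the alkyne partner and a free acid held as its ammonium carboxylate. No ring is closed and no stereocentre is created; C3 and C6 are remote spectators and the E geometry is set in 17 and transferred unchanged. The step needs oxidative addition into the alkenyl C–I bond rather than attack on the O–O bond, which the room-temperature reactivity of an unhindered E-iodoalkene and the shielding of the peroxide by the fully substituted ketal carbon should secure. It also needs cross-coupling over oxidative alkyne dimerisation, secured by exclusion of oxygen and a slight excess of 17, and tolerance of the acid, which stays as a carboxylate too remote from the alkyne to cyclise onto it.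

**Compound list**

1 | tert-butyl(but-3-en-1-yloxy)dimethylsilane | C=CCCO[Si](C)(C)C(C)(C)C | starting material
2 | rac-tert-butyldimethyl[2-(oxiran-2-yl)ethoxy]silane | C1OC1CCO[Si](C)(C)C(C)(C)C | intermediate
3 | tert-butyldimethyl{2-[(2S)-oxiran-2-yl]ethoxy}silane | CC(C)(C)[Si](C)(C)OCC[C@H]1CO1 | intermediate
4 | (4-bromobut-1-yn-1-yl)trimethylsilane | C[Si](C)(C)C#CCCBr | starting material
5 | 3-chloro-2-(chloromethyl)prop-1-ene | C=C(CCl)CCl | starting material
6 | [4-(trimethylsilyl)but-3-yn-1-yl]magnesium bromide | C[Si](C)(C)C#CCC[Mg]Br | intermediate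
7 | [6-(chloromethyl)hept-6-en-1-yn-1-yl]trimethylsilane | C[Si](C)(C)C#CCCCC(=C)CCl | intermediate
8 | [2-methylidene-7-(trimethylsilyl)hept-6-yn-1-yl]magnesium chloride | C[Si](C)(C)C#CCCCC(=C)C[Mg]Cl | intermediate
9 | (3R)-1-[(tert-butyldimethylsilyl)oxy]-6-methylidene-11-(trimethylsilyl)undec-10-yn-3-ol | C[Si](C)(C)C#CCCCC(=C)CC[C@H](CCO[Si](C)(C)C(C)(C)C)O | intermediate
10 | (3R)-1-[(tert-butyldimethylsilyl)oxy]-6-methylidene-11-(trimethylsilyl)undec-10-yn-3-yl methanesulfonate | C[Si](C)(C)C#CCCCC(=C)CC[C@H](CCO[Si](C)(C)C(C)(C)C)OS(C)(=O)=O | intermediate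
11 | (3R)-1-[(tert-butyldimethylsilyl)oxy]-6-hydroperoxy-6-methoxy-11-(trimethylsilyl)undec-10-yn-3-yl methanesulfonate, both C6 epimers | C[Si](C)(C)C#CCCCC(OC)(OO)CC[C@H](CCO[Si](C)(C)C(C)(C)C)OS(C)(=O)=O | intermediate
12 | tert-butyl(2-{(3S,6R)-6-methoxy-6-[5-(trimethylsilyl)pent-4-yn-1-yl]-1,2-dioxan-3-yl}ethoxy)dimethylsilane | C[Si](C)(C)C#CCCC[C@]1(OC)CC[C@@H](CCO[Si](C)(C)C(C)(C)C)OO1 | intermediate
13 | 2-[(3S,6R)-6-methoxy-6-(pent-4-yn-1-yl)-1,2-dioxan-3-yl]ethan-1-ol | C#CCCC[C@]1(OC)CC[C@@H](CCO)OO1 | intermediate
14 | 2-[(3S,6R)-6-methoxy-6-(pent-4-yn-1-yl)-1,2-dioxan-3-yl]acetic acid | C#CCCC[C@]1(OC)CC[C@@H](CC(=O)O)OO1 | intermediate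
15 | undec-1-yne | CCCCCCCCCC#C | starting material
16 | (E)-bis(2-methylpropyl)(undec-1-en-1-yl)alane | CCCCCCCCC/C=C/[Al](CC(C)C)CC(C)C | intermediate
17 | (E)-1-iodoundec-1-ene | CCCCCCCCC/C=C/I | intermediate
18 | 2-[(3S,6R)-6-[(6E)-hexadec-6-en-4-yn-1-yl]-6-methoxy-1,2-dioxan-3-yl]acetic acid | CCCCCCCCC/C=C/C#CCCC[C@]1(OC)CC[C@@H](CC(=O)O)OO1 | target

**Count.** Total steps: 11. Longest linear sequence: 9 steps (steps 1, 2, 4, 5, 6, 7, 8, 9, 11).

**Steps most likely to fail**

Step 11. The low-valent palladium, the phosphine or the copper salt may cleave the O–O bond reductively, the terminal alkyne may dimerise oxidatively, or the carboxylate may bind copper and stall transmetalation. The fallback sets out from 13 and 17 and moves the union ahead of the oxidation, so that a neutral alcohol is coupled. Sonogashira coupling of 13 with 17 (PdCl2(PPh3)2, CuI, iPr2NH, THF, rt) would give 2-[(3S,6R)-6-[(6E)-hexadec-6-en-4-yn-1-yl]-6-methoxy-1,2-dioxan-3-yl]ethan-1-ol F1. Oxidation of F1 with TEMPO and PhI(OAc)2 in aqueous MeCN comes back to the route at 18.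

Step 7. The 6-exo displacement at the secondary carbon may be outrun by base-induced elimination of the mesylate or by base-induced fragmentation of the hydroperoxyketal, and at best half of the material can have the wanted C6 configuration. The fallback sets out from 10 and builds the two C–O bonds separately, with C6 under thermodynamic control. Displacement of the mesylate by the caesium salt of 2-hydroperoxy-2-methoxypropane (CsOH·H2O, DMF, 0 °C, the hydroperoxide in slight excess over the base), with inversion, would give tert-butyl({(3S)-3-[(2-methoxypropan-2-yl)peroxy]-6-methylidene-11-(trimethylsilyl)undec-10-yn-1-yl}oxy)dimethylsilane F2. Ozonolysis of F2 in the presence of pyridine (O3, pyridine, CH2Cl2, −78 °C) would give the ketone (9S)-11-[(tert-butyldimethylsilyl)oxy]-9-[(2-methoxypropan-2-yl)peroxy]-1-(trimethylsilyl)undec-1-yn-6-one F3. TsOH (cat.) in MeOH should then remove the peroxide protecting group, close the hydroperoxide onto the ketone, convert the peroxyhemiketal into the methyl ketal with the anomerically favoured axial methoxy group, and cleave the silyl ether. This would give 2-{(3S,6R)-6-methoxy-6-[5-(trimethylsilyl)pent-4-yn-1-yl]-1,2-dioxan-3-yl}ethan-1-ol F4. K2CO3 in MeOH removes the alkynyl silyl group of F4 and comes back to the route at 13.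

Step 9. Acetic acid released from PhI(OAc)2 may solvolyse the peroxyketal before the oxidation is complete, or the oxidation may stall at the β-peroxy aldehyde, which can then lose the peroxide by β-elimination. The fallback sets out from 13 and replaces the one-pot oxoammonium oxidation by two separate oxidations through an isolated aldehyde. Dess–Martin periodinane with NaHCO3 in CH2Cl2 at 0 °C would give 2-[(3S,6R)-6-methoxy-6-(pent-4-yn-1-yl)-1,2-dioxan-3-yl]acetaldehyde F5. Immediate chlorite oxidation of F5 (NaClO2, NaH2PO4, 2-methylbut-2-ene, tBuOH/H2O) comes back to the route at 14.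

**Further compounds**

F1 | step 11 | 2-[(3S,6R)-6-[(6E)-hexadec-6-en-4-yn-1-yl]-6-methoxy-1,2-dioxan-3-yl]ethan-1-ol | CCCCCCCCC/C=C/C#CCCC[C@]1(OC)CC[C@@H](CCO)OO1
F2 | step 7 | tert-butyl({(3S)-3-[(2-methoxypropan-2-yl)peroxy]-6-methylidene-11-(trimethylsilyl)undec-10-yn-1-yl}oxy)dimethylsilane | C[Si](C)(C)C#CCCCC(=C)CC[C@@H](CCO[Si](C)(C)C(C)(C)C)OOC(C)(C)OC
F3 | step 7 | (9S)-11-[(tert-butyldimethylsilyl)oxy]-9-[(2-methoxypropan-2-yl)peroxy]-1-(trimethylsilyl)undec-1-yn-6-one | C[Si](C)(C)C#CCCCC(=O)CC[C@@H](CCO[Si](C)(C)C(C)(C)C)OOC(C)(C)OC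
F4 | step 7 | 2-{(3S,6R)-6-methoxy-6-[5-(trimethylsilyl)pent-4-yn-1-yl]-1,2-dioxan-3-yl}ethan-1-ol | C[Si](C)(C)C#CCCC[C@]1(OC)CC[C@@H](CCO)OO1
F5 | step 9 | 2-[(3S,6R)-6-methoxy-6-(pent-4-yn-1-yl)-1,2-dioxan-3-yl]acetaldehyde | C#CCCC[C@]1(OC)CC[C@@H](CC=O)OO1
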